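**Strategy**

The hemiketal carbon C4 is a masked ketone of the seven-membered ring, flanked by C3, which carries the C1 methylene bound to pyranone C3′ and neighbours C12. This array is the retron of a radical ring enlargement. The pyranone radical adds to the terminal carbon of a vinyl group on quaternary C12 of a cis-fused cyclohexanone–cyclopentanone (13); the C3 radical then inserts into the C4–C12 bond by a Dowd–Beckwith 1,2-acyl shift. One operation forms C1–C3′ and C3–C4, turns the six-membered ketone into the seven-membered one and erases the C12 stereocentre of the precursor, so its epimers converge. Sulfoxide elimination and acid then release the enone and the hemiketal.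

Key step: step 8

Remark (numbering used throughout, taken from the target): pyranone O1′, C2′(=O), C3′, C4′(O), C5′(Me), C6′(Me); C1 = CH2 on C3′; C3 = ring-fusion CH; C4 = hemiketal carbon; C5 = CH(OH); C6 = ketone; C7 = C(OH) shared by the seven- and five-membered rings; C8 = enone β-carbon; C9 = enone α-CH; C10 = cyclopentenone C=O; C11 = CMe2; C12 = CHMe.

Remark (assumption): 4-hydroxy-5,6-dimethyl-2H-pyran-2-one (14) is taken as a catalogue compound.

Remark (assumption): C3, C4 and C5 of the target lie α to a carbonyl or at a hemiketal and are taken to be the thermodynamically preferred configurations (trans-fused dihydropyran, axial hemiketal OH); they are reached by equilibration in step 10. Centres that are erased or equilibrated later are left undefined in the SMILES of 11–17.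

**Route**

Step 1
Reactants: 1 2,2-dimethylcyclopentane-1,3-dione
Product: 2 2,2-dimethylcyclopent-4-ene-1,3-dione
Conditions: IBX (1.5 equiv), DMSO, 70 °C
Reagents that add atoms: none
Why: IBX dehydrogenation of a ketone (Nicolaou) should act on the only CH2–CH2 unit, which lies between the two carbonyl groups, to give the symmetric enedione; no stereocentre is formed.

Step 2
Reactants: 2 2,2-dimethylcyclopent-4-ene-1,3-dione; 3 ethynyltrimethylsilane
Product: 4 (R)-4-hydroxy-5,5-dimethyl-4-[(trimethylsilyl)ethynyl]cyclopent-2-en-1-one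
Conditions: Me2Zn (3 equiv), (R,R)-N,N′-bis(3,5-di-tert-butylsalicylidene)-1,2-cyclohexanediamine (20 mol %), toluene, 0 °C to rt; 1 M HCl work-up
Reagents that add atoms: none
Why: Zinc–salen-catalysed enantioselective alkynylzinc addition to a ketone should add 1,2 to one of the two homotopic carbonyl groups, whose faces differ by a quaternary carbon against a flat CH=CH, and so set C7 (the antipodal ligand is used if the induction proves opposite).

Step 3
Reactants: 4 (R)-4-hydroxy-5,5-dimethyl-4-[(trimethylsilyl)ethynyl]cyclopent-2-en-1-one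
Product: 6 (S)-4-ethynyl-5,5-dimethyl-4-[(triethylsilyl)oxy]cyclopent-2-en-1-one, via silyl ether 5 (not isolated)
Conditions: TESOTf, 2,6-lutidine, CH2Cl2, −78 to 0 °C; then K2CO3 (0.2 equiv), MeOH, 0 °C
Reagents that add atoms: triethylsilyl triflate CC[Si](CC)(CC)OS(=O)(=O)C(F)(F)F
Why: O-silylation of the tertiary alcohol followed by methanolysis of the alkynyl C–Si bond should give the terminal alkyne; the silyl ether blocks retro-aldol opening of the 4-hydroxycyclopentenone in the basic steps that follow, and C7 is untouched (its descriptor changes only by priority).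

Step 4
Reactants: 6 (S)-4-ethynyl-5,5-dimethyl-4-[(triethylsilyl)oxy]cyclopent-2-en-1-one; 7 tigloyl chloride
Product: 8 (S)-5,5-dimethyl-4-[(E)-4-methyl-3-oxohex-4-en-1-yn-1-yl]-4-[(triethylsilyl)oxy]cyclopent-2-en-1-one
Conditions: PdCl2(PPh3)2 (2 mol %), CuI (4 mol %), Et3N, THF, rt
Reagents that add atoms: none
Why: Acyl Sonogashira coupling of a terminal alkyne with an acid chloride should give the ynone directly (C5–C4 bond) with retention of the tigloyl alkene geometry.

Step 5
Reactants: 8 ynone
Product: 9 (R)-5,5-dimethyl-4-{2-[(E)-3-methyl-2-oxopent-3-en-1-yl]-1,3-dioxolan-2-yl}-4-[(triethylsilyl)oxy]cyclopent-2-en-1-one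
Conditions: ethylene glycol (3 equiv), KOtBu (10 mol %), THF, 0 °C to rt
Reagents that add atoms: ethylene glycol OCCO
Why: Double oxa-Michael addition of a 1,2-diol to the ynone (the second addition a 5-exo-trig closure) should fix C6 at the ketone level as a dioxolane and leave C4 as an isolated ketone with a single α-CH2 (C5).

Step 6
Reactants: 9 β-keto dioxolane
Product: 11 α-triethylsilyloxy ketone (C5–OTES, epimer mixture at C5), via silyl dienol ether 10 (not isolated)
Conditions: LiN(SiMe3)2, TESCl, THF, −78 °C; then DMDO, acetone/CH2Cl2, −78 to 0 °C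
Reagents that add atoms: chlorotriethylsilane CC[Si](Cl)(CC)CC; dimethyldioxirane CC1(C)OO1
Why: Rubottom oxidation: kinetic α′-deprotonation at C5 (the only sp3 α-CH, as the cyclopentenone has none) with internal silyl quench, epoxidation of the electron-rich enol ether and 1,4-silyl shift should install the C5 oxygen as its silyl ether; the C5 configuration is not controlled and is equilibrated in step 10.

Step 7
Reactants: 11 α-triethylsilyloxy ketone
Product: 13 cis-fused bicyclic diketone carrying Me and vinyl on quaternary C12 and SPh on C9, via potassium enolate 12 (not isolated)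
Conditions: KN(SiMe3)2, THF, −78 to −20 °C; then PhSSO2Ph, −78 °C
Reagents that add atoms: S-phenyl benzenethiosulfonate O=S(=O)(Sc1ccccc1)c1ccccc1
Why: Intramolecular Michael addition of the tigloyl dienolate through its α-carbon (deconjugative α-alkylation, 6-exo-trig) onto C8 of the cyclopentenone should form the C8–C12 bond and the quaternary vinyl centre; the three-atom tether enforces cis ring fusion (C8–H cis to the C7 oxygen), and the resulting C10 enolate is sulfenylated regiospecifically at C9 (C9 and C12 are formed as mixtures and are erased in steps 9 and 8).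

Step 8
Reactants: 13 cis-fused bicyclic diketone; 14 4-hydroxy-5,6-dimethyl-2H-pyran-2-one
Product: 15 ring-enlarged adduct (cycloheptanone with C3 bearing the CH2–pyranone arm; in ring–chain equilibrium with its cyclic hemiketal)
Conditions: 14 (1.5 equiv), [Ir(dF(CF3)ppy)2(dtbbpy)]PF6 (1 mol %), iPr3SiSH (2 mol %), 2,6-lutidine (20 mol %), MeCN, 450 nm LEDs, 40 °C
Reagents that add atoms: none
Why: The photoexcited iridium complex should oxidise the lutidine-paired enol of 14 to the electrophilic C3′ radical, which adds to the terminal vinyl carbon C1 of 13; the secondary C3 radical then closes 3-exo-trig onto the C4 ketone and the cyclopropyloxy radical opens by β-scission of C4–C12 (Dowd–Beckwith 1,2-acyl shift), so that C1–C3′ and C3–C4 are formed and C4–C12 is broken before the thiol returns a hydrogen atom to the tertiary C12 radical and the reduced iridium complex regenerates the thiol. The closest known reaction types are the radical-triggered 1,2-carbonyl migration and ring expansion of α-vinyl ketones and the photoredox/thiol hydroalkylation of alkenes by 1,3-dicarbonyl compounds. The seven-membered ring arises by ring enlargement (3-exo-trig closure, then fragmentation), while the dihydropyran ring appears here only as the hemiketal tautomer (6-exo-trig attack of the pyranone OH on C4) and is fixed in step 10. C12 should be set by hydrogen transfer to the convex face of the cis-fused bicycle, anti to the cyclopentanone ring, which is the target configuration; C3 is not controlled here and is equilibrated α to C4 in step 10; the C12 configuration of 13 is irrelevant because that centre becomes a planar radical. The step needs attack at C1 (electrophilic radical on a monosubstituted alkene), migration of C4 only (C8 is sp3 because the enone is stored as the α-phenylthio ketone, so no 1,2-alkenyl shift can compete) and rearrangement before hydrogen transfer to C3, which the activated α-silyloxy ketone and the low thiol loading should secure.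

Step 9
Reactants: 15 ring-enlarged adduct
Product: 17 cyclopentenone (C8=C9), via sulfoxide 16 (not isolated)
Conditions: mCPBA (1.0 equiv), CH2Cl2, −78 °C; then pyridine, toluene, 90 °C
Reagents that add atoms: none
Why: Sulfide oxidation and thermal syn-elimination of the β-keto sulfoxide (sulfoxide pyrolysis) should unveil the enone toward C8–H, the only β-hydrogen, without an oxidant that could attack the free hydroxypyranone or the cycloheptanone; C7 and C12 are untouched.

Step 10
Reactants: 17 cyclopentenone
Product: 18 CNP0525404.1 (target)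
Conditions: 2 M HCl, THF/H2O, 40 °C
Reagents that add atoms: water O
Why: Acid hydrolysis of both silyl ethers and of the dioxolane should free the C5 and C7 hydroxyls and the C6 ketone, after which the pyranone OH closes onto C4 (6-exo-trig hemiketalisation); C3 and C5 (each α to a carbonyl in the open form) and C4 should equilibrate under the acid to the trans-fused hemiketal with axial OH.

**Compound list**

1 | 2,2-dimethylcyclopentane-1,3-dione | O=C1CCC(=O)C1(C)C | starting material
2 | 2,2-dimethylcyclopent-4-ene-1,3-dione | O=C1C=CC(=O)C1(C)C | intermediate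
3 | ethynyltrimethylsilane | C#C[Si](C)(C)C | starting material
4 | (R)-4-hydroxy-5,5-dimethyl-4-[(trimethylsilyl)ethynyl]cyclopent-2-en-1-one (carbinol carbon = C7) | C[Si](C)(C)C#C[C@@]1(O)C=CC(=O)C1(C)C | intermediate
5 | (R)-5,5-dimethyl-4-[(triethylsilyl)oxy]-4-[(trimethylsilyl)ethynyl]cyclopent-2-en-1-one | C[Si](C)(C)C#C[C@@]1(O[Si](CC)(CC)CC)C=CC(=O)C1(C)C | intermediate
6 | (S)-4-ethynyl-5,5-dimethyl-4-[(triethylsilyl)oxy]cyclopent-2-en-1-one | C#C[C@@]1(O[Si](CC)(CC)CC)C=CC(=O)C1(C)C | intermediate
7 | tigloyl chloride, (E)-2-methylbut-2-enoyl chloride | C/C=C(\C)C(Cl)=O | starting material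
8 | (S)-5,5-dimethyl-4-[(E)-4-methyl-3-oxohex-4-en-1-yn-1-yl]-4-[(triethylsilyl)oxy]cyclopent-2-en-1-one | C/C=C(\C)C(=O)C#C[C@@]1(O[Si](CC)(CC)CC)C=CC(=O)C1(C)C | intermediate
9 | (R)-5,5-dimethyl-4-{2-[(E)-3-methyl-2-oxopent-3-en-1-yl]-1,3-dioxolan-2-yl}-4-[(triethylsilyl)oxy]cyclopent-2-en-1-one | C/C=C(\C)C(=O)CC1(OCCO1)[C@@]2(O[Si](CC)(CC)CC)C=CC(=O)C2(C)C | intermediate
10 | triethylsilyl dienol ether of 9 (C4(OTES)=C5, cross-conjugated with the tigloyl alkene) | C/C=C(\C)C(O[Si](CC)(CC)CC)=CC1(OCCO1)[C@@]2(O[Si](CC)(CC)CC)C=CC(=O)C2(C)C | intermediate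
11 | α-triethylsilyloxy ketone: 9 carrying OTES on C5 (C7 R, C5 epimer mixture) | C/C=C(\C)C(=O)C(O[Si](CC)(CC)CC)C1(OCCO1)[C@@]2(O[Si](CC)(CC)CC)C=CC(=O)C2(C)C | intermediate
12 | potassium C10 enolate of the Michael adduct (cis-fused, C8–H cis to C7–O) | C=CC1(C)C(=O)C(O[Si](CC)(CC)CC)C2(OCCO2)[C@@]3(O[Si](CC)(CC)CC)[C@@H]1C=C([O-])C3(C)C.[K+] | intermediate
13 | cis-fused bicyclo[4.3.0]nonane-dione: six-membered ring C12(Me)(vinyl)–C4(=O)–C5H(OTES)–C6(spiro-1,3-dioxolane)–C7(OTES)–C8H, five-membered ring C8H–C9H(SPh)–C10(=O)–C11Me2–C7; C7 R, C8–H cis to C7–O, mixture at C5, C9, C12 | C=CC1(C)C(=O)C(O[Si](CC)(CC)CC)C2(OCCO2)[C@@]3(O[Si](CC)(CC)CC)[C@@H]1C(Sc4ccccc4)C(=O)C3(C)C | intermediate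
14 | 4-hydroxy-5,6-dimethyl-2H-pyran-2-one | Cc1oc(=O)cc(O)c1C | starting material
15 | ring-enlarged adduct: cis-fused bicyclo[5.3.0]decane-dione with C3H(CH2–pyranon-3′-yl)–C4(=O)–C5H(OTES)–C6(dioxolane)–C7(OTES)–C8H–C12H(Me), C9–SPh; C12 as in the target, mixture at C3, C5, C9 | Cc1oc(=O)c(CC2C(=O)C(O[Si](CC)(CC)CC)C3(OCCO3)[C@@]4(O[Si](CC)(CC)CC)[C@H](C(Sc5ccccc5)C(=O)C4(C)C)[C@@H]2C)c(O)c1C | intermediate
16 | C9 phenyl sulfoxide of 15 | Cc1oc(=O)c(CC2C(=O)C(O[Si](CC)(CC)CC)C3(OCCO3)[C@@]4(O[Si](CC)(CC)CC)[C@H](C(S(=O)c5ccccc5)C(=O)C4(C)C)[C@@H]2C)c(O)c1C | intermediate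
17 | cyclopentenone: 15 with C8=C9 in place of C8–H/C9–SPh (C7 R, C12 R, mixture at C3, C5) | Cc1oc(=O)c(CC2C(=O)C(O[Si](CC)(CC)CC)C3(OCCO3)[C@@]4(O[Si](CC)(CC)CC)C(=CC(=O)C4(C)C)[C@@H]2C)c(O)c1C | intermediate
18 | CNP0525404.1 | Cc1oc(=O)c2c(c1C)O[C@]1(O)[C@H](O)C(=O)[C@@]3(O)C(=CC(=O)C3(C)C)[C@H](C)[C@H]1C2 | target

**Step count and risks**

Total step count: 10. Longest linear sequence: 10 steps (1 to 18); 3, 7 and 14 enter as purchased partners.

Steps most likely to fail:

1. Step 8. Hydrogen-atom transfer to the secondary C3 radical may outrun the 1,2-acyl shift and give the unrearranged hydroalkylation product; the photocatalytic chain may turn over poorly; or hydrogen may be delivered to the wrong face of C12. The fallback sets out from 13 and returns at 15, and makes the C1–C3′ bond by polar chemistry instead. Sodium benzenesulfinate and AcOH with the same iridium photocatalyst under blue light should add a sulfonyl radical to C1 and trigger the same ring enlargement, terminated by the sulfinic acid (a slower hydrogen donor than a thiol), to give the β-sulfonyl cycloheptanone F1. DBU should then expel benzenesulfinate (E1cB) to give the α-methylene cycloheptanone F2, to which the pyranone 14 adds in the same flask by Michael addition to give 15.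

2. Step 2. Enantiofacial discrimination at the enedione carbonyl may be insufficient, or conjugate addition may compete. The fallback sets out from 2 and returns at 4, relaying chirality through a disposable C10 carbinol. CBS reduction (Me-CBS oxazaborolidine, BH3·SMe2; antipode chosen for the S alcohol) of one carbonyl should give (S)-4-hydroxy-5,5-dimethylcyclopent-2-en-1-one F3. TBSCl/imidazole gives its silyl ether F4. Lithium (trimethylsilyl)acetylide (from 3 and n-BuLi, with CeCl3, THF, −78 °C) should add anti to the silyloxy group to give the propargylic alcohol F5. HF·pyridine removes the TBS group to give the diol F6, and MnO2 oxidises the allylic secondary alcohol back to the enone, giving 4.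

3. Step 7. The dienolate may react through its γ-carbon or fail to close onto the congested C8, or the base may open the dioxolane by retro-oxa-Michael reaction. The fallback sets out from 11 and returns at 13, and moves the ring closure to a Lewis-acid manifold. Soft enolisation (TESOTf, Et3N, −78 °C) should give the triethylsilyl dienol ether F7. Catalytic HNTf2 in CH2Cl2 at −78 °C should then effect a silyl-transfer Mukaiyama–Michael cyclisation to the C10 silyl enol ether F8, and PhSCl should sulfenylate C9 to give 13.

Further compounds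
F1 | step 8 | β-sulfonyl cycloheptanone: 15 with CH2–SO2Ph on C3 in place of the CH2–pyranonyl arm | O=S(=O)(CC1C(=O)C(O[Si](CC)(CC)CC)C2(OCCO2)[C@@]3(O[Si](CC)(CC)CC)[C@H](C(Sc4ccccc4)C(=O)C3(C)C)[C@@H]1C)c1ccccc1
F2 | step 8 | α-methylene cycloheptanone (C1=C3–C4=O) | C=C1C(=O)C(O[Si](CC)(CC)CC)C2(OCCO2)[C@@]3(O[Si](CC)(CC)CC)[C@H](C(Sc4ccccc4)C(=O)C3(C)C)[C@@H]1C
F3 | step 2 | (S)-4-hydroxy-5,5-dimethylcyclopent-2-en-1-one | O=C1C=C[C@H](O)C1(C)C
F4 | step 2 | (S)-4-[(tert-butyldimethylsilyl)oxy]-5,5-dimethylcyclopent-2-en-1-one | O=C1C=C[C@H](O[Si](C)(C)C(C)(C)C)C1(C)C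
F5 | step 2 | (1R,4S)-4-[(tert-butyldimethylsilyl)oxy]-5,5-dimethyl-1-[(trimethylsilyl)ethynyl]cyclopent-2-en-1-ol | C[Si](C)(C)C#C[C@@]1(O)C=C[C@H](O[Si](C)(C)C(C)(C)C)C1(C)C
F6 | step 2 | (1R,4S)-5,5-dimethyl-1-[(trimethylsilyl)ethynyl]cyclopent-2-ene-1,4-diol | C[Si](C)(C)C#C[C@@]1(O)C=C[C@H](O)C1(C)C
F7 | step 7 | triethylsilyl dienol ether of 11 (C1H2=C3H–C12(Me)=C4(OTES)) | C=CC(C)=C(O[Si](CC)(CC)CC)C(O[Si](CC)(CC)CC)C1(OCCO1)[C@@]2(O[Si](CC)(CC)CC)C=CC(=O)C2(C)C
F8 | step 7 | C10 triethylsilyl enol ether of the cis-fused Michael adduct | C=CC1(C)C(=O)C(O[Si](CC)(CC)CC)C2(OCCO2)[C@@]3(O[Si](CC)(CC)CC)[C@@H]1C=C(O[Si](CC)(CC)CC)C3(C)C
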